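A direct plan would add the aryllithium from an O-allyl, O-silyl protected 4-bromo-3-hydroxybenzyl alcohol to 1,3-dichloroacetone and, after exchanging the silyl ether for the (R)-2-methylbutanoate, arrive at the dichlorohydrin A1.
It would then close A1 diastereoselectively to the (chloromethyl)oxirane A2 with a halohydrin dehalogenase, open A2 with acetate, reclose with base to the (acetoxymethyl)oxirane A3, open A3 with angelate to the allyl ether A4, and cleave the allyl ether with zerovalent palladium.
Weakest would be the desymmetrising oxirane closure of A1: it alone would set C8, on a tertiary, ortho-substituted aryl carbinol outside the proven substrate range of these enzymes, and chloride could reopen A2 to A1.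
Next would be the acetate opening, base reclosure and angelate opening from A2 to A4: a tertiary alkoxide would sit beside acyloxymethyl arms under basic conditions, and an acyl shift between the two arms, which alone distinguish the C8 epimers, would erase the configuration.
Third would be the final deallylation of A4 with a nucleophilic amine on the triester, where the freed phenoxide and the amine could both take acyl groups from the most precious material.
In addition, six protecting-group and redox steps would be spent before A1, which has no stereocentre at C8.

**Plan of the new route**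
Locants: ring A (the benzene ring) is C1–C6, with C1 carrying C7H2O, C3 the phenolic OH and C4 the carbinol C8, whose arms are C9 (angelate) and C10 (acetate).
The retrosynthesis cuts the O10–acetyl bond last, returns C10 to an ester carbon, and then cuts C4–C8 between ring A and a 3-angeloyloxypyruvate; the O7–acyl and O9–C9 bonds are cut on the two small fragments.
Ring A is bought and never protected; no oxirane or other ring arises at any stage.
Enabling feature: the free O–H on C3 of ring A lies ortho to C4, C4 is para to C1 (the unhindered ortho carbon), and C8 is a tertiary benzylic carbinol whose neighbour C10 can be carried as an ester carbonyl. A metal phenoxide can therefore deliver C4 to the ketone of an alpha-keto ester and create the C4–C8 bond and the C8 configuration together.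
Because C9 enters as the finished angelate (made by carboxylate alkylation) and C10 as an ester, C8 is never prochiral: no desymmetrisation, no oxirane relay under base and no final deprotection are needed.

Key step: step 3

Assumption: the sense of induction of the binaphtholate–titanium centre towards this new keto ester cannot be taken from precedent; the route is written with the (R)-ligand, and (S)-BINOL would be used instead if the first run gave the (2R)-hydroxy ester.

**Step 1**
Reactants: 1 3-(hydroxymethyl)phenol; 2 (R)-2-methylbutanoic acid
Product: 3 (3-hydroxyphenyl)methyl (2R)-2-methylbutanoate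
Conditions: PPh3 (1.2 equiv), DIAD (1.2 equiv), THF, 0 °C to rt
Reagents that add atoms: none
Why: Chemoselective Mitsunobu esterification, in which the benzylic hydroxyl is activated as its alkoxyphosphonium ion and displaced by the carboxylate, which outcompetes the much less acidic phenol as pronucleophile, while the acid is never activated as an acyl donor and so keeps its alpha stereocentre.

**Step 2**
Reactants: 4 angelic acid ((2Z)-2-methylbut-2-enoic acid); 5 ethyl 3-bromo-2-oxopropanoate (ethyl bromopyruvate)
Product: 7 ethyl 3-{[(2Z)-2-methylbut-2-enoyl]oxy}-2-oxopropanoate, via potassium angelate 6 (not isolated)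
Conditions: KHCO3 (1.1 equiv), DMF, 0 °C to rt
Reagents that add atoms: none
Why: Carboxylate O-alkylation (SN2) on the activated alpha-bromo ketone, in which angelic acid acts only as a nucleophile so that its Z double bond cannot isomerise through an acyl-activated species, and bicarbonate is too weak a base to enolise the keto ester appreciably.

**Step 3**
Reactants: 3 (3-hydroxyphenyl)methyl (2R)-2-methylbutanoate; 7 ethyl 3-{[(2Z)-2-methylbut-2-enoyl]oxy}-2-oxopropanoate
Product: 8 ethyl (2S)-2-hydroxy-2-[2-hydroxy-4-({[(2R)-2-methylbutanoyl]oxy}methyl)phenyl]-3-{[(2Z)-2-methylbut-2-enoyl]oxy}propanoate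
Conditions: (R)-1,1'-bi-2-naphthol ((R)-BINOL, 22 mol %), Ti(OiPr)4 (20 mol %), 4 Å MS, CH2Cl2, −20 °C to rt
Reagents that add atoms: none
Why: Proposed new method: the phenol of 3 exchanges onto the binaphtholate-bound tetravalent titanium centre, the ketone and ethyl ester oxygens of 7 chelate the same metal, and ring carbon C4 of the aryloxide adds to the ketone carbon (the future C8) through a closed six-membered transition state (Ti–O–C3–C4···C8–O), after which the dienone tautomerises back to the phenol and proton exchange with fresh 3 releases the product. The closest known reactions are the ortho-specific hydroxyalkylation of titanium and magnesium phenoxides by pyruvate and glyoxylate esters, stereoselective so far through chiral ester auxiliaries, and the binaphtholate–titanium-catalysed enantioselective Friedel–Crafts hydroxyalkylation of electron-rich arenes by glyoxylates and trifluoropyruvate; ligand control with a simple phenol and a non-fluorinated 3-acyloxypyruvate has not been shown. No ring is closed in this step. The new stereocentre C8 is controlled by the binaphtholate ligand, which shields one face of the chelated ketone so that C4 is delivered to the face giving the (2S)-hydroxy ester, the arrangement that becomes 8R once C10 is reduced. The step needs site selectivity for C4 over C2 and C6, secured by delivery from the metal-bound oxygen on C3 (ortho only) and by the C7 side chain that crowds C2, chemoselectivity for the ketone over the ester carbonyls, secured by the two-point binding that only the alpha-keto ester offers, and face selectivity between the CO2Et and CH2O-angeloyl arms, secured by the same chelate that holds the ester syn to the ketone oxygen. The benzylic ester at C7 is meta to the phenoxide oxygen and so cannot ionise to a quinone methide under the Lewis acid.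

**Step 4**
Reactants: 8 ethyl (2S)-2-hydroxy-2-[2-hydroxy-4-({[(2R)-2-methylbutanoyl]oxy}methyl)phenyl]-3-{[(2Z)-2-methylbut-2-enoyl]oxy}propanoate
Product: 9 (2R)-2,3-dihydroxy-2-[2-hydroxy-4-({[(2R)-2-methylbutanoyl]oxy}methyl)phenyl]propyl (2Z)-2-methylbut-2-enoate
Conditions: BH3·SMe2 (2.2 equiv), NaBH4 (5 mol %), THF, 0 °C to rt; MeOH quench
Reagents that add atoms: none
Why: Hydroxyl-directed borane reduction of an alpha-hydroxy ester (the reaction type that reduces only the hydroxyl-bearing ester of malate diesters), in which the C8 hydroxyl becomes an alkoxyborane that, activated by catalytic borohydride, delivers hydride through a five-membered transition state to the adjacent ester carbon C10 alone, so that the C7 and C9 esters stay, the non-basic medium and the boron-bound state of O10 until the methanol quench suppress the O9-to-O10 angeloyl shift that would invert C8, and C8 itself is untouched (its descriptor changes from S to R only through the new priorities).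

**Step 5**
Reactants: 9 (2R)-2,3-dihydroxy-2-[2-hydroxy-4-({[(2R)-2-methylbutanoyl]oxy}methyl)phenyl]propyl (2Z)-2-methylbut-2-enoate
Product: 10 (2R)-3-(acetyloxy)-2-hydroxy-2-[2-hydroxy-4-({[(2R)-2-methylbutanoyl]oxy}methyl)phenyl]propyl (2Z)-2-methylbut-2-enoate
Conditions: immobilised Candida antarctica lipase B, vinyl acetate (5 equiv), MTBE, 30 °C
Reagents that add atoms: vinyl acetate, C=COC(C)=O
Why: Lipase-catalysed irreversible transesterification through the acetyl-enzyme, in which the serine hydrolase accepts the one primary aliphatic hydroxyl (O10) as nucleophile and leaves the phenol and the tertiary alcohol, loss of acetaldehyde makes the acylation irreversible, and the neutral medium without base keeps the angeloyl group on O9 so that C8 retains its configuration (9 is used directly after step 4 to give acyl migration no time).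

**Compound list**
1 | 3-(hydroxymethyl)phenol | OCc1cccc(O)c1 | starting material
2 | (R)-2-methylbutanoic acid | CC[C@@H](C)C(=O)O | starting material
3 | (3-hydroxyphenyl)methyl (2R)-2-methylbutanoate | CC[C@@H](C)C(=O)OCc1cccc(O)c1 | intermediate
4 | angelic acid, (2Z)-2-methylbut-2-enoic acid | C/C=C(/C)C(=O)O | starting material
5 | ethyl 3-bromo-2-oxopropanoate (ethyl bromopyruvate) | CCOC(=O)C(=O)CBr | starting material
6 | potassium (2Z)-2-methylbut-2-enoate (potassium angelate) | C/C=C(/C)C(=O)[O-].[K+] | intermediate (not isolated)
7 | ethyl 3-{[(2Z)-2-methylbut-2-enoyl]oxy}-2-oxopropanoate | C/C=C(/C)C(=O)OCC(=O)C(=O)OCC | intermediate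
8 | ethyl (2S)-2-hydroxy-2-[2-hydroxy-4-({[(2R)-2-methylbutanoyl]oxy}methyl)phenyl]-3-{[(2Z)-2-methylbut-2-enoyl]oxy}propanoate | C/C=C(/C)C(=O)OC[C@](O)(C(=O)OCC)c1ccc(COC(=O)[C@H](C)CC)cc1O | intermediate
9 | (2R)-2,3-dihydroxy-2-[2-hydroxy-4-({[(2R)-2-methylbutanoyl]oxy}methyl)phenyl]propyl (2Z)-2-methylbut-2-enoate | C/C=C(/C)C(=O)OC[C@](O)(CO)c1ccc(COC(=O)[C@H](C)CC)cc1O | intermediate
10 | (2R)-3-(acetyloxy)-2-hydroxy-2-[2-hydroxy-4-({[(2R)-2-methylbutanoyl]oxy}methyl)phenyl]propyl (2Z)-2-methylbut-2-enoate | C/C=C(/C)C(=O)OC[C@](O)(COC(C)=O)c1ccc(COC(=O)[C@H](C)CC)cc1O | target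

**Step count**
Total steps: 5. Longest linear sequence: 4 steps (steps 1, 3, 4 and 5; step 2 makes the second fragment).

**Steps most likely to fail**

Step 3 (Proposed new method).
- The titanium aryloxide may be too weak a nucleophile for the ketone at a loading that still turns over, because the product binds the metal as a chelating diolate.
- The angeloyl carbonyl may compete for the metal and lower the facial selectivity.
- The sense of induction may be the opposite of the one needed.

Fallback with known chemistry, setting out from 3 and 4 and returning at 9: the same bond is made under control of an ester auxiliary. 3-Bromopyruvic acid and (+)-menthol (TsOH, toluene, azeotropic removal of water) would give (1S,2R,5S)-5-methyl-2-(propan-2-yl)cyclohexyl 3-bromo-2-oxopropanoate F1. Alkylation of potassium angelate from 4 with F1 (KHCO3, DMF) would give (1S,2R,5S)-5-methyl-2-(propan-2-yl)cyclohexyl 3-{[(2Z)-2-methylbut-2-enoyl]oxy}-2-oxopropanoate F2. The chlorotitanium phenoxide of 3 (TiCl4, CH2Cl2, −30 °C) would then be hydroxyalkylated at C4 by F2 to give (1S,2R,5S)-5-methyl-2-(propan-2-yl)cyclohexyl (2S)-2-hydroxy-2-[2-hydroxy-4-({[(2R)-2-methylbutanoyl]oxy}methyl)phenyl]-3-{[(2Z)-2-methylbut-2-enoyl]oxy}propanoate F3. F3 and its C8 epimer are diastereomers and should be separable. The borane reduction of step 4 applied to F3 would release menthol and return to the route at 9. The menthol antipode that favours the (2S) epimer would be chosen; the compounds are written here with (+)-menthol.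

Step 4.
- Borane may hydroborate the angelate double bond in competition with the directed ester reduction.
- The angeloyl group may shift from O9 to O10 during work-up, which would lower the diastereomeric purity.

Fallback setting out from 8 and returning at 9: the ester to be reduced is first activated as an aryl ester instead of relying on hydroxyl delivery. Acid-catalysed lactonisation of 8 (pyridinium p-toluenesulfonate, toluene, 60 °C) would give [(3S)-3-hydroxy-6-({[(2R)-2-methylbutanoyl]oxy}methyl)-2-oxo-2,3-dihydro-1-benzofuran-3-yl]methyl (2Z)-2-methylbut-2-enoate F4. Its phenolic lactone carbonyl is far more electrophilic than the alkyl and conjugated esters and should be reduced alone by NaBH4 (THF–EtOH, −30 °C, AcOH quench) to give 9. Any F4 that forms already in step 3 would converge on 9 in the same way.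

Step 5.
- The neopentyl-type primary hydroxyl beside the quaternary C8 may be a slow substrate for the lipase, leaving time for angeloyl migration in 9.
- The phenol may be partly acetylated.

Fallback setting out from 9 and returning at 10: both reactive hydroxyls are acetylated and the aryl acetate is then removed. Ac2O in pyridine at 0 °C without an acyl-transfer catalyst (so that the tertiary hydroxyl stays free) would give (2R)-3-(acetyloxy)-2-[2-(acetyloxy)-4-({[(2R)-2-methylbutanoyl]oxy}methyl)phenyl]-2-hydroxypropyl (2Z)-2-methylbut-2-enoate F5. Selective methanolysis of the phenolic acetate (NH4OAc, MeOH, rt), which is much faster than that of the alkyl esters, would then give 10.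

**Further compounds**
F1 | step 3 | (1S,2R,5S)-5-methyl-2-(propan-2-yl)cyclohexyl 3-bromo-2-oxopropanoate | C[C@H]1CC[C@@H]([C@H](C1)OC(=O)C(=O)CBr)C(C)C
F2 | step 3 | (1S,2R,5S)-5-methyl-2-(propan-2-yl)cyclohexyl 3-{[(2Z)-2-methylbut-2-enoyl]oxy}-2-oxopropanoate | C[C@H]1CC[C@@H]([C@H](C1)OC(=O)C(=O)COC(=O)/C(C)=C\C)C(C)C
F3 | step 3 | (1S,2R,5S)-5-methyl-2-(propan-2-yl)cyclohexyl (2S)-2-hydroxy-2-[2-hydroxy-4-({[(2R)-2-methylbutanoyl]oxy}methyl)phenyl]-3-{[(2Z)-2-methylbut-2-enoyl]oxy}propanoate | C[C@H]1CC[C@@H]([C@H](C1)OC(=O)[C@@](O)(COC(=O)/C(C)=C\C)c2ccc(COC(=O)[C@H](C)CC)cc2O)C(C)C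
F4 | step 4 | [(3S)-3-hydroxy-6-({[(2R)-2-methylbutanoyl]oxy}methyl)-2-oxo-2,3-dihydro-1-benzofuran-3-yl]methyl (2Z)-2-methylbut-2-enoate | C/C=C(/C)C(=O)OC[C@]1(O)C(=O)Oc2cc(COC(=O)[C@H](C)CC)ccc21
F5 | step 5 | (2R)-3-(acetyloxy)-2-[2-(acetyloxy)-4-({[(2R)-2-methylbutanoyl]oxy}methyl)phenyl]-2-hydroxypropyl (2Z)-2-methylbut-2-enoate | C/C=C(/C)C(=O)OC[C@](O)(COC(C)=O)c1ccc(COC(=O)[C@H](C)CC)cc1OC(C)=O
A1 | direct plan | [4-(1,3-dichloro-2-hydroxypropan-2-yl)-3-(prop-2-en-1-yloxy)phenyl]methyl (2R)-2-methylbutanoate | ClCC(O)(CCl)c1ccc(COC(=O)[C@H](C)CC)cc1OCC=C
A2 | direct plan | {4-[(2R)-2-(chloromethyl)oxiran-2-yl]-3-(prop-2-en-1-yloxy)phenyl}methyl (2R)-2-methylbutanoate | ClC[C@]1(CO1)c1ccc(COC(=O)[C@H](C)CC)cc1OCC=C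
A3 | direct plan | {4-[(2S)-2-[(acetyloxy)methyl]oxiran-2-yl]-3-(prop-2-en-1-yloxy)phenyl}methyl (2R)-2-methylbutanoate | CC(=O)OC[C@@]1(CO1)c1ccc(COC(=O)[C@H](C)CC)cc1OCC=C
A4 | direct plan | (2R)-3-(acetyloxy)-2-hydroxy-2-[4-({[(2R)-2-methylbutanoyl]oxy}methyl)-2-(prop-2-en-1-yloxy)phenyl]propyl (2Z)-2-methylbut-2-enoate | C/C=C(/C)C(=O)OC[C@](O)(COC(C)=O)c1ccc(COC(=O)[C@H](C)CC)cc1OCC=C
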